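All runs are simulated for an exercise; scatter was added.

X cannot come straight from Z. Add up the alpha run at 0.500 min: Z stands at 1.0% and X at 9.3%, so the rest of the charge sits in a form no column shows. Read X therefore as two clocks, a rise out of that unseen form and a later fall.

| flask | Z | Q | temperature | remark | time |
|---|---|---|---|---|---|
| alpha | 2 M | 190 mM | 15 °C | run made earlier |  |
| beta | 2 M | 420 mM | 37 °C | run made earlier |  |
| eta | 3 M | 280 mM | 15 °C | run made earlier |  |
| noon | 2.0 M | 280 mM | 25 °C |  | 6.0 min |
| spring | 2.0 M | 280 mM | 5 °C |  | 6.0 min |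
| dawn | 2.0 M | 280 mM |  | at 5 °C until 2.0 min, from then on at 45 °C | 6.0 min |
| autumn | 2.0 M | 280 mM | 45 °C |  | 6.0 min |

| run | time / min | X / % | Z / % |
|---|---|---|---|
| alpha | 0.500 | 9.3 | 1.0 |
| alpha | 1.50 | 25.8 | 0 |
| alpha | 2.50 | 38.7 | 0 |
| alpha | 4.00 | 47.4 | 0 |
| alpha | 6.00 | 53.6 | 0.2 |
| alpha | 8.00 | 55.0 | 0 |
| beta | 0.250 | 51.6 | 0 |
| beta | 0.333 | 57.1 | 1.5 |
| beta | 0.500 | 60.9 | 0 |
| beta | 1.00 | 61.1 | 0.2 |
| beta | 1.50 | 56.1 | 0.8 |
| beta | 3.00 | 43.9 | 0 |
| eta | 0.667 | 18.2 | 0 |
| eta | 1.00 | 26.0 | 0 |
| eta | 2.00 | 42.8 | 0.4 |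
| eta | 4.00 | 55.6 | 0 |
| eta | 8.00 | 59.2 | 0 |

(readings scatter by 1 percentage point)

- the flask that comes out highest in amount of X, in percent of the Z charged, or "all alike" when all lie within 1.5 percentage points (noon / spring / dawn / autumn / all alike)
- X at the end, in percent of the Z charged, noon
- X at the end, in percent of the Z charged, spring
- X at the end, in percent of the Z charged, dawn
- X at the end, in percent of the Z charged, autumn



Get the rise two ways. Take the height from eta's last reading, 59.2%, and put one early reading of each run against it: alpha gives a rise constant of 0.382 min⁻¹, eta 0.578 min⁻¹. Their ratio, 1.51, stands beside the ratio of [Q], 1.47, though the two runs differ in the charge of Z as well, so treat the rise as pseudo-first-order, with a constant proportional to [Q].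

Now go to the other end. In beta, X drops from 61.1% at 1.00 min to 43.9% at 3.00 min, a fall of 0.165 min⁻¹. At 15 °C the fall hides under the last of the rise, so divide that out. Alpha then gives 0.0163 min⁻¹ and eta 0.00790 min⁻¹. These two part. Each is a small difference of readings with a scatter of 1 percentage point, and alpha's span is shorter than eta's, so alpha's is the looser. Keep the mean, 0.0121 min⁻¹, as a reading and nothing firmer.

Join the ends. On a reciprocal-temperature scale 25 °C lies near the middle of 15 °C and 37 °C, so take geometric means. That gives 0.0447 min⁻¹ for noon; call it the fall constant, the share of X lost per minute once the rise is over. Beta's own rise constant is 5.03 min⁻¹, and with beta scaled to noon's [Q], noon's comes to 1.39 min⁻¹. Its time is far shorter than 6.0 min, so noon is on its fall when read. The height, extrapolated back from the late readings of eta and beta, is 68.9%, and my own reckoning for noon is 52.7%.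

The forecast says “Noon comes out highest” and gives 52% for noon, 41% for spring, 19% for dawn and 11% for autumn, so it names noon.

The flasks give 52.3% for noon, 44.8% for spring, 20.3% for dawn and 10.8% for autumn, with noon highest.

    Z → D (k = 0.0644 s⁻¹, Ea = 75.0 kJ mol⁻¹)
    D → E (k = 3.96 × 10⁻⁴ s⁻¹, Ea = 82.0 kJ mol⁻¹)
    Q + D ⇌ Q + X (K = 3.10, k = 0.00782 M⁻¹ s⁻¹, Ea = 67.0 kJ mol⁻¹, ΔH = 6.00 kJ mol⁻¹)
    (constants at 5 °C)

Noon is past its best when read: X stood higher at 3.00 min, at 59.0%. Carry the fall constant from there to 6.0 min and it gives 51.6%, beside the 52.3% found. Now leave noon standing until 15 min, with amounts and temperature held. From 52.3%, the same constant over 9.00 min gives 35.0%, and that flask reads 34.5%.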